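**Retrosynthetic overview**
- The only ring, the γ-lactone, is closed last, as in the presumed biosynthesis: a (3S)-3-hydroxy fatty ester is joined through its α-carbon to the keto carbon of a pyruvate C3 unit, and the 3-hydroxyl lactonises onto the pyruvate carboxyl.
- The pyruvate unit is ethyl 3-(trimethylsilyl)pyruvate, so that loss of the former keto oxygen is a regiospecific Peterson elimination to the exocyclic methylene. The ring carbon bearing CO2H is set by 1,2-induction (anti addition gives the cis lactone).
- The 3-hydroxy ester comes from asymmetric hydrogenation of a β-keto ester, itself made from acetoacetate dianion and (S)-14-bromotetradecan-2-ol.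
- The bromo alcohol comes from 11-bromoundec-1-ene and (S)-propylene oxide (side-chain carbinol from the chiral pool); the silylpyruvate from Me3SiCH2MgCl and diethyl oxalate.

Assumption: the SMILES is read as the cis lactone (2S,3S)-2-[(14S)-14-hydroxypentadecyl]-4-methylidene-5-oxooxolane-3-carboxylic acid; Me3SiCH2MgCl, n-BuLi and LiN(iPr)2 are bought as solutions.

**Step 1**
Reactants: 1 11-bromoundec-1-ene; 2 (S)-2-methyloxirane ((S)-propylene oxide)
Product: 4 (2S)-tetradec-13-en-2-ol, via undec-10-enylmagnesium bromide 3 (not isolated)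
Conditions: Mg, THF, 45 °C; then CuI (10 mol %), 2, −30 → 0 °C; aq. NH4Cl
Reagents that add atoms: none
Why: Copper-catalysed Grignard opening of a monosubstituted epoxide (SN2 at the unsubstituted CH2) leaves the C–O stereocentre of 2 untouched, so it becomes the (S)-carbinol of the side chain.

**Step 2**
Reactants: 4 (2S)-tetradec-13-en-2-ol
Product: 5 (2S)-14-bromotetradecan-2-ol
Conditions: HBr (g), dibenzoyl peroxide (5 mol %), hexane, 0 °C
Reagents that add atoms: hydrogen bromide, Br
Why: Peroxide-initiated radical-chain (Kharasch, anti-Markovnikov) hydrobromination puts bromine on the terminal carbon, and in cold hexane the secondary alcohol is neither substituted nor racemised.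

**Step 3**
Reactants: 5 (2S)-14-bromotetradecan-2-ol; 6 tert-butyl 3-oxobutanoate (tert-butyl acetoacetate)
Product: 8 tert-butyl (17S)-17-hydroxy-3-oxooctadecanoate, via acetoacetate dianion 7 (not isolated)
Conditions: 6 (2.5 equiv), NaH, THF, 0 °C; n-BuLi, 0 °C; then 5, 0 °C → rt; 1 M HCl, 0 °C
Reagents that add atoms: none
Why: Huckin–Weiler γ-alkylation of the acetoacetate dianion, whose terminal carbanion is the more nucleophilic site, by the primary bromide; one of the 2.5 equivalents of dianion is used up deprotonating the free hydroxyl, which then stays inert as its alkoxide.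

**Step 4**
Reactants: 8 tert-butyl (17S)-17-hydroxy-3-oxooctadecanoate
Product: 9 tert-butyl (3S,17S)-3,17-dihydroxyoctadecanoate
Conditions: [RuCl(p-cymene)((S)-BINAP)]Cl (0.5 mol %), H2 (10 bar), MeOH, 50 °C
Reagents that add atoms: none
Why: Noyori asymmetric hydrogenation of a β-keto ester, in which the ester-chelated ketone is reduced within the (S)-BINAP pocket to the (3S)-alcohol (the sense known for acetoacetates and long-chain 3-oxoalkanoates, typically above 97% ee), while the isolated (17S)-carbinol is not touched.

**Step 5**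
Reactants: 10 (trimethylsilyl)methylmagnesium chloride, Me3SiCH2MgCl; 11 diethyl oxalate
Product: 12 ethyl 2-oxo-3-(trimethylsilyl)propanoate (ethyl 3-(trimethylsilyl)pyruvate)
Conditions: 10 (1.0 M in Et2O) added to 11 (1.5 equiv), THF, −78 °C; AcOH (1.1 equiv), −78 °C; pentane, filter, distil (Kugelrohr), use fresh
Reagents that add atoms: none
Why: Mono-acylation of a Grignard reagent by diethyl oxalate (the tetrahedral magnesium alkoxide is stable at −78 °C and collapses only on quench) is the standard α-keto ester synthesis, and the anhydrous AcOH quench spares the C–Si bond of the α-silyl ketone.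

**Step 6**
Reactants: 9 tert-butyl (3S,17S)-3,17-dihydroxyoctadecanoate; 12 ethyl 2-oxo-3-(trimethylsilyl)propanoate
Product: 17 (2S,3S)-2-[(14S)-14-hydroxypentadecyl]-4-methylidene-5-oxooxolane-3-carboxylic acid, via trilithium trianion 13 (not isolated), via open-chain aldol adduct 14 (not isolated), via silyl hydroxy lactone 15 (not isolated), via tert-butyl ester 16 (not isolated)
Conditions: LiN(iPr)2 (3.3 equiv), THF, −78 → −30 °C; 12 (1.5 equiv), −78 °C, 1 h; CF3CO2H (excess), −78 °C → rt; evaporate; CF3CO2H/CH2Cl2 1:2, rt; then aq. THF, rt; no basic work-up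
Reagents that add atoms: none
Why: Proposed new method: the trianion 13 plays the part of the 3-hydroxyacyl unit and 12 that of pyruvate, so that Fráter–Seebach aldol addition of the lithium-chelated enolate to the very electrophilic keto group, from the face anti to the C-3 alkyl chain, sets the new centre as (2R) (anti, at least 9:1 expected), the 3-hydroxyl then lactonises onto the ethyl ester to give the cis-lactone 15, and CF3CO2H triggers anti (Peterson) elimination of Me3SiOH from the tertiary β-hydroxysilane, which can only place the double bond exocyclic and never exposes the base-labile cis centre to base, before it cleaves the tert-butyl ester; the closest known reactions are the Fráter–Seebach α-hydroxyalkylation of β-hydroxy ester dianions by ketones and the Hudrlik–Peterson olefination of α-silyl ketones by organolithium reagents followed by acid.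

**Compound list**
1 | 11-bromoundec-1-ene | C=CCCCCCCCCCBr | starting material
2 | (S)-2-methyloxirane | C[C@H]1CO1 | starting material
3 | undec-10-enylmagnesium bromide, CH2=CH(CH2)9MgBr | C=CCCCCCCCCC[Mg]Br | intermediate
4 | (2S)-tetradec-13-en-2-ol | C[C@H](O)CCCCCCCCCCC=C | intermediate
5 | (2S)-14-bromotetradecan-2-ol | C[C@H](O)CCCCCCCCCCCCBr | intermediate
6 | tert-butyl 3-oxobutanoate | CC(=O)CC(=O)OC(C)(C)C | starting material
7 | sodium lithium dianion of tert-butyl 3-oxobutanoate | [Na+].[Li+].C=C([O-])C=C([O-])OC(C)(C)C | intermediate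
8 | tert-butyl (17S)-17-hydroxy-3-oxooctadecanoate | C[C@H](O)CCCCCCCCCCCCCC(=O)CC(=O)OC(C)(C)C | intermediate
9 | tert-butyl (3S,17S)-3,17-dihydroxyoctadecanoate | C[C@H](O)CCCCCCCCCCCCC[C@H](O)CC(=O)OC(C)(C)C | intermediate
10 | (trimethylsilyl)methylmagnesium chloride, Me3SiCH2MgCl | C[Si](C)(C)C[Mg]Cl | starting material
11 | diethyl oxalate | CCOC(=O)C(=O)OCC | starting material
12 | ethyl 2-oxo-3-(trimethylsilyl)propanoate | CCOC(=O)C(=O)C[Si](C)(C)C | intermediate
13 | trilithium trianion of 9 (3,17-dialkoxide ester enolate) | [Li+].[Li+].[Li+].C[C@H]([O-])CCCCCCCCCCCCC[C@H]([O-])C=C([O-])OC(C)(C)C | intermediate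
14 | 1-tert-butyl 4-ethyl (2R)-2-[(1S,15S)-1,15-dihydroxyhexadecyl]-3-hydroxy-3-[(trimethylsilyl)methyl]butanedioate (C-3 epimers) | CCOC(=O)C(O)(C[Si](C)(C)C)[C@@H]([C@@H](O)CCCCCCCCCCCCC[C@H](C)O)C(=O)OC(C)(C)C | intermediate
15 | tert-butyl (2S,3R)-4-hydroxy-2-[(14S)-14-hydroxypentadecyl]-5-oxo-4-[(trimethylsilyl)methyl]oxolane-3-carboxylate (C-4 epimers) | C[Si](C)(C)CC1(O)C(=O)O[C@@H](CCCCCCCCCCCCC[C@H](C)O)[C@H]1C(=O)OC(C)(C)C | intermediate
16 | tert-butyl (2S,3S)-2-[(14S)-14-hydroxypentadecyl]-4-methylidene-5-oxooxolane-3-carboxylate | C=C1C(=O)O[C@@H](CCCCCCCCCCCCC[C@H](C)O)[C@H]1C(=O)OC(C)(C)C | intermediate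
17 | (2S,3S)-2-[(14S)-14-hydroxypentadecyl]-4-methylidene-5-oxooxolane-3-carboxylic acid | C=C1C(=O)O[C@@H](CCCCCCCCCCCCC[C@H](C)O)[C@H]1C(=O)O | target

**Totals**
Total step count: 6. Longest linear sequence: 5 (steps 1, 2, 3, 4, 6; step 5 makes the C3 reagent).

**Steps most likely to fail**

Step 6 (key cascade). The trianion may deprotonate 12 instead of adding to it, the aldolate may revert on warming, or CF3CO2H may be too weak to drive the Peterson elimination next to a lactone carbonyl. The fallback sets out from 9 and comes back at 16. The trianion 13, made from 9 as before, is added at −78 °C to commercial ethyl 3-bromo-2-oxopropanoate and quenched cold with AcOH to give 1-tert-butyl 4-ethyl (2R)-3-(bromomethyl)-2-[(1S,15S)-1,15-dihydroxyhexadecyl]-3-hydroxybutanedioate F1. PPTS in CH2Cl2 closes the lactone to tert-butyl (2S,3R)-4-(bromomethyl)-4-hydroxy-2-[(14S)-14-hydroxypentadecyl]-5-oxooxolane-3-carboxylate F2. Zinc dust in AcOH/THF then removes bromide and hydroxyl by reductive β-elimination of the bromohydrin, again regiospecifically exocyclic and base-free, to give 16, which CF3CO2H/CH2Cl2 converts into 17 as in step 6.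

Step 5 (the α-silyl keto ester). Compound 12 may lose silicon on work-up, rearrange to the silyl enol ether on distillation, or be contaminated by double addition. The fallback sets out from 10 and comes back at 12. NiCl2(dppp)-catalysed Kumada coupling of 10 with ethyl 2-bromoprop-2-enoate gives ethyl 2-[(trimethylsilyl)methyl]prop-2-enoate F3 (also purchasable). Ozonolysis (O3, CH2Cl2, −78 °C; PPh3) cleaves the methylene carbon and delivers 12 in a neutral, water-free solution that is used directly without distillation.

Step 3 (dianion alkylation by a hydroxy bromide). The long-chain bromo alkoxide may aggregate and react sluggishly, or be consumed by elimination. The fallback sets out from 1, 2 and 6 and comes back at 9, so that steps 2 to 4 are replaced. Dianion 7 is alkylated with the hydroxyl-free bromide 1 to give tert-butyl 3-oxopentadec-14-enoate F4. Epoxide 2 is opened with CH2=CHMgBr and CuI (cat.) to give (2S)-pent-4-en-2-ol F5. Cross-metathesis of F4 with excess F5 (second-generation Grubbs catalyst, CH2Cl2, 40 °C) gives tert-butyl (17S)-17-hydroxy-3-oxooctadec-14-enoate F6 as an E/Z mixture. Hydrogenation with [RuCl(p-cymene)((S)-BINAP)]Cl in MeOH, followed by Pd/C and H2 in the same vessel, reduces the keto group enantioselectively and saturates the alkene to give 9.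

**Further compounds**
F1 | step 6 | 1-tert-butyl 4-ethyl (2R)-3-(bromomethyl)-2-[(1S,15S)-1,15-dihydroxyhexadecyl]-3-hydroxybutanedioate (C-3 epimers) | CCOC(=O)C(O)(CBr)[C@@H]([C@@H](O)CCCCCCCCCCCCC[C@H](C)O)C(=O)OC(C)(C)C
F2 | step 6 | tert-butyl (2S,3R)-4-(bromomethyl)-4-hydroxy-2-[(14S)-14-hydroxypentadecyl]-5-oxooxolane-3-carboxylate (C-4 epimers) | BrCC1(O)C(=O)O[C@@H](CCCCCCCCCCCCC[C@H](C)O)[C@H]1C(=O)OC(C)(C)C
F3 | step 5 | ethyl 2-[(trimethylsilyl)methyl]prop-2-enoate | C=C(C[Si](C)(C)C)C(=O)OCC
F4 | step 3 | tert-butyl 3-oxopentadec-14-enoate | C=CCCCCCCCCCCC(=O)CC(=O)OC(C)(C)C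
F5 | step 3 | (2S)-pent-4-en-2-ol | C[C@H](O)CC=C
F6 | step 3 | tert-butyl (17S)-17-hydroxy-3-oxooctadec-14-enoate (E/Z mixture) | C[C@H](O)CC=CCCCCCCCCCCC(=O)CC(=O)OC(C)(C)C
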